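The amounts to watch in cedar are two small ones: free catalyst and impurity, each a fraction of a millimolar.

| setting | cedar | oak | flask |
|---|---|---|---|
| left-handed substrate | 0.30 M | 0.30 M | 0.30 M |
| right-handed substrate | 0.30 M | 0.30 M | 0.30 M |
| reagent | 1.1 equiv | 0.74 equiv | 1.10 equiv |
| free catalyst | 0.05 mol% | 0.05 mol% | 0.05 mol% |
| impurity | 0.21 mM | 0.21 mM | 0.21 mM |
| temperature | 60 °C | 66 °C | 60 °C |
| remark | the very flask that is asked about, followed so far | run made earlier |  |
| time |  |  | 6.0 h |

| run | time / min | left-handed product / % | left-handed substrate / % |
|---|---|---|---|
| cedar | 20.0 | 9.0 | 33.3 |
| cedar | 50.0 | 8.8 | 33.7 |
| cedar | 90.0 | 8.7 | 33.3 |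
| cedar | 150 | 9.3 | 33.2 |
| cedar | 240 | 8.2 | 33.6 |
| oak | 4.00 | 8.7 | 38.6 |
| oak | 8.00 | 6.9 | 38.7 |
| oak | 12.0 | 6.5 | 38.5 |
| oak | 15.0 | 6.0 | 39.0 |
| oak | 20.0 | 5.8 | 38.6 |

(scatter of a reading: 0.3 percentage points)

- free catalyst is single-handed; left-handed substrate and right-handed substrate are mirror images of each other, charged as a racemate, each of them at the stated concentration
- removed left-handed product is counted in
- the numbers in the tables scatter by 0.3 percentage points (one standard deviation)
- additions bring no volume worth counting

- ochre: change nothing and wait 3.0 h more
- teal: at 6.0 h take out 90% of the left-handed product then present, then wait 3.0 h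
- green: at 6.0 h raise the temperature by 10 K, then wait 3.0 h
- blue: at 6.0 h add reagent, 100% of the amount charged, then wait 3.0 h
- red: at 6.0 h add free catalyst, 100% of the amount charged, then wait 3.0 h

1. left-handed product, in percent of the left-handed substrate and right-handed substrate together first charged, at 6.0 h
2. the option that brings most further left-handed product ("none" if no option brings more than 2 percentage points) (ochre / teal / green / blue / red / none)
3. left-handed product present, with what was taken out counted in, in percent of the left-handed substrate and right-handed substrate together first charged, after ochre
4. left-handed product present, with what was taken out counted in, in percent of the left-handed substrate and right-handed substrate together first charged, after red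

1. In cedar, left-handed substrate stands at 33.3% from the first reading and in oak at 38.6%, so both runs stop early. Cedar has used 0.100 M of left-handed substrate against 0.330 M of reagent charged, so reagent is still there. Left-handed product reads about half of the left-handed substrate consumed, and in oak it sinks within minutes, which reads as racemisation to right-handed product.

2. My own reckoning replaces the falling reagent curve by its mean, the charge minus half the use. The logarithmic fall of left-handed substrate per mean reagent is then 1.45 /M in cedar and 1.38 /M in oak, nearly equal. So cedar and oak, which differ in temperature as well as in reagent, read as if the free catalyst worked for a span of like length in both.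

3. Both runs charge 0.150 mM of free catalyst against 0.21 mM of impurity, so impurity is the larger. Suppose one impurity removes one catalyst. Then the quantity to carry is the impurity margin, c(impurity) minus c(free catalyst): 0.0600 mM. On this supposition, while it is positive, the impurity can take a whole dose of free catalyst.

4. My estimate is therefore that cedar stays at the mean reading of 8.80%, through ochre too.

5. Red adds 0.150 mM. The margin should take its share and 0.0900 mM should stay free. Reagent, about 0.230 M, is less than the roughly 0.500 M of the two substrates together, so it should be the limiting reagent. Left-handed and right-handed product together should then reach 55.0% of the charge, and racemisation should share this equally: about 27.5%.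

6. The weak link is whether 3.0 h suffices. In oak, at 66 °C, the stop came before 4.00 min, with mean catalyst below its charge, so on this reckoning the rate constant there is at least 2300 /M²/min. Taken over to cedar as a rough value, with reagent as it stands when the wait begins, this gives a half-life of left-handed substrate under the free catalyst of about 14.6 min, shorter than the wait.

The forecast gives 8.7% at 6.0 h, 8.7% after ochre, red as best, and 13.8% after red, on the ground that “a similar dose gives about the same first-order extent”. My figure for red is higher; the two part on the second dose.

Cedar gives 8.80% at 6.0 h, 8.80% after ochre and 27.5% after red, a gain of 19 percentage points, which makes red best. At 360 min cedar holds 0% of its free catalyst and 29% of its impurity. The margin is 28.6% of the charged impurity.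

    reagent + free catalyst + left-handed substrate → free catalyst + left-handed product (k = 17800 /M²/min, Ea = 39.0 kJ/mol)
    reagent + free catalyst + right-handed substrate → free catalyst + right-handed product (k = 931 /M²/min, Ea = 50.0 kJ/mol)
    free catalyst + impurity → spent catalyst (k = 15000 /M/min, Ea = 49.0 kJ/mol)
    left-handed product ⇌ right-handed product (k = 0.0656 /min, Ea = 93.0 kJ/mol)
    (constants at 60 °C)

In a neighbour flask with 0.085 mol% of free catalyst, the margin is −0.0450 mM, so 17.6% of that catalyst should stay free and left-handed product should approach 27.5%. At 360 min the neighbour flask computes to 17.6% free catalyst and 27.5% of left-handed product, with 0% reagent left.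

The data come from a simulation from invented constants.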